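## Retrosynthetic overview

1. Lehualide H is achiral and has one ring, a fully substituted 2-pyrone (O1, C2=O, C3-OMe, C4-OMe, C5-Me, C6-decyl). The terminal C–S bond is cut first (Mitsunobu reaction after desilylation), which leads back to the 10-silyloxydecyl pyrone.
2. Feature on which the plan rests: once the lactone carbonyl C2 is taken out of the pyrone ring, the five atoms left, O1–C6=C5–C4=C3(–H), are the linear (γ-deprotonated) dienolate of an open-chain β-methoxy enone. It is nucleophilic at both ends, O1 and C3.
3. Key disconnection: C2–C3 and C2–O1 are both cut to carbon monoxide. The only ring is made in this one step, an oxidative cyclocarbonylation with Pd(OAc)2 and benzoquinone.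
4. The dienolate is brought in as its O-silyl ether, made from the enone under soft, equilibrating conditions. This fixes the linear regiochemistry and avoids mixing an alkali enolate with a quinone; chain-side deprotonation would give the cross-conjugated dienolate, which cannot close and would only be dehydrogenated.
5. The enone is cut at the C6–chain bond into a Weinreb amide (from methyl 4-methoxyacetoacetate by C-methylation, O-methylation and aminolysis) and the Grignard reagent of silylated 10-bromodecan-1-ol.

Key step: step 7

Assumption: enol ethers 4, 6 and 11 are drawn as the E isomers (methoxy group trans to the carbonyl group) expected under equilibrating acid conditions, and 12 as the 1Z,3Z isomer that is able to close. Step 6 removes the first geometry and palladium-bound forms can rotate in step 7, so geometrical mixtures can be carried forward.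

## Route

Step 1
Reactants: 1 methyl 4-methoxyacetoacetate
Product: 2 methyl 4-methoxy-2-methyl-3-oxobutanoate (racemic)
Conditions: MeI (1.0 equiv), K2CO3, acetone, rt to 40 °C
Reagents that add atoms: iodomethane, CI
Why: Alkylation of a β-keto ester enolate: the weak base deprotonates only the doubly activated C2, the soft electrophile MeI reacts there at carbon, one equivalent limits double methylation, and the new stereocentre is racemic and of no consequence because C2 becomes sp2 in step 2.

Step 2
Reactants: 2 methyl 4-methoxy-2-methyl-3-oxobutanoate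
Product: 4 methyl (E)-3,4-dimethoxy-2-methylbut-2-enoate, via dimethyl ketal 3 (not isolated)
Conditions: HC(OMe)3, H2SO4 (cat.), MeOH, 50 °C; then TsOH (cat.), 130 °C, MeOH distilled off
Reagents that add atoms: trimethyl orthoformate, COC(OC)OC
Why: Enol etherification with an orthoester: acid-catalysed ketalisation of the ketone gives 3, which on heating with acid loses methanol toward the acidic C2–H to give the conjugated β-methoxy enoate, the E isomer with the methoxy group trans to the ester being favoured under these equilibrating conditions.

Step 3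
Reactants: 4 methyl (E)-3,4-dimethoxy-2-methylbut-2-enoate; 5 N,O-dimethylhydroxylamine hydrochloride
Product: 6 (E)-N,3,4-trimethoxy-N,2-dimethylbut-2-enamide
Conditions: 5 (1.5 equiv), iPrMgCl (3.0 equiv), THF, −20 °C to rt; sat. aq. NH4Cl
Reagents that add atoms: N,O-dimethylhydroxylamine hydrochloride 5, CNOC.Cl
Why: Weinreb amide formation by aminolysis of the ester with the chloromagnesium amide made in the flask from 5 and iPrMgCl, a small and strongly nucleophilic reagent that should reach even this donor-deactivated ester carbonyl, while the tetrasubstituted β-carbon is too hindered for addition–elimination of its methoxy group.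

Step 4
Reactants: 7 10-bromodecan-1-ol
Product: 8 (10-bromodecyloxy)(tert-butyl)dimethylsilane
Conditions: TBSCl, imidazole, CH2Cl2, 0 °C to rt
Reagents that add atoms: tert-butyldimethylsilyl chloride, CC(C)(C)[Si](C)(C)Cl
Why: Standard imidazole-promoted silylation of a primary alcohol, needed because a free hydroxyl group would quench the Grignard reagent of step 5, with the alkyl bromide left untouched.

Step 5
Reactants: 8 (10-bromodecyloxy)(tert-butyl)dimethylsilane; 6 (E)-N,3,4-trimethoxy-N,2-dimethylbut-2-enamide
Product: 11 (E)-14-(tert-butyldimethylsilyloxy)-1,2-dimethoxy-3-methyltetradec-2-en-4-one, via silyloxydecylmagnesium bromide 9 (not isolated), via bromomagnesium adduct 10 (not isolated)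
Conditions: Mg turnings, I2 (cat.), THF, 45 °C; then 6, THF, 0 °C to rt; sat. aq. NH4Cl
Reagents that add atoms: none
Why: Grignard formation followed by Weinreb ketone synthesis: adduct 10 is held as a five-membered N-methoxy magnesium chelate until the quench, so the ketone is released only when no organometallic is left, which prevents both a second addition and displacement of the β-methoxy group, and the silyl ether is inert in both stages.

Step 6
Reactants: 11 (E)-14-(tert-butyldimethylsilyloxy)-1,2-dimethoxy-3-methyltetradec-2-en-4-one
Product: 12 (1Z,3Z)-4,14-bis(tert-butyldimethylsilyloxy)-1,2-dimethoxy-3-methyltetradeca-1,3-diene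
Conditions: TBSOTf (1.3 equiv), Et3N (2.5 equiv), CH2Cl2, 0 °C to rt; filtration through Et3N-deactivated silica
Reagents that add atoms: tert-butyldimethylsilyl triflate, CC(C)(C)[Si](C)(C)OS(=O)(=O)C(F)(F)F
Why: Soft enolisation with a silyl triflate and a tertiary amine, the standard way from enones to extended silyl dienol ethers, should work here because O-silylation places most of the positive charge on C4 beside the better donor OMe, so that the amine takes the neighbouring CH2OMe proton, which its own oxygen also acidifies inductively, in preference to a chain-side proton, while reprotonation by Et3NH+ lets any cross-conjugated isomer drain into the linear diene, and the 1Z geometry keeps the C3 methoxy group away from C5.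

Step 7
Reactants: 12 (1Z,3Z)-4,14-bis(tert-butyldimethylsilyloxy)-1,2-dimethoxy-3-methyltetradeca-1,3-diene; 13 carbon monoxide
Product: 16 6-[10-(tert-butyldimethylsilyloxy)decyl]-3,4-dimethoxy-5-methyl-2H-pyran-2-one, via oxapalladacycle 14 (not isolated), via acylpalladacycle 15 (not isolated)
Conditions: Pd(OAc)2 (10 mol %), CO (1 atm), 1,4-benzoquinone (1.5 equiv, slow addition), AcOH (1.0 equiv), MeCN with 10 vol % DMSO, 45 °C
Reagents that add atoms: carbon monoxide 13, [C-]#[O+]
Why: Proposed new method: Pd(OAc)2 displaces the enol silyl group of 12 as in the first stage of a Saegusa–Ito oxidation, and the oxygen-tethered divalent palladium is attacked by the electron-rich C3 terminus, acetate taking the C3 proton, to give six-membered oxapalladacycle 14 (Pd, O1, C6, C5, C4, C3). CO inserts into the Pd–C3 bond (new C2–C3 bond) to give seven-membered acylpalladacycle 15, and C(acyl)–O reductive elimination (new C2–O1 bond) closes the only ring, the six-membered lactone, in an overall [5+1] carbonylative annulation, while benzoquinone and AcOH return zerovalent palladium to Pd(OAc)2. The closest known reaction type is the Pd(OAc)2-catalysed oxidative cyclocarbonylation of 2-vinylphenols to coumarins, in which the same O–C=C–C=C–H array is built into an arene; an acyclic ketone dienolate has not been shown to do this. No stereocentre is formed, and the double-bond geometry of 12 is not binding because oxygen-, C5- and C3-bound palladium forms interconvert by rotation. The step needs site selectivity for C3–H over chain-side dehydrogenation and over C5: the silyl group fixes the linear dienolate, in which no chain hydrogen is β to palladium, C5 is fully substituted and cannot give a palladacycle, and palladium at C3 has no β-hydrogen, so only hydride loss from the C5 methyl group competes and CO saturation of the metal works against it. The silyl ether is used in place of an alkali dienolate, and the quinone is added slowly, because quinones add to or oxidise free enolates and electron-rich dienes.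

Step 8
Reactants: 16 6-[10-(tert-butyldimethylsilyloxy)decyl]-3,4-dimethoxy-5-methyl-2H-pyran-2-one
Product: 17 6-(10-hydroxydecyl)-3,4-dimethoxy-5-methyl-2H-pyran-2-one
Conditions: HF·pyridine, pyridine, THF, 0 °C to rt
Reagents that add atoms: none
Why: Fluoride-driven cleavage of a primary silyl ether, powered by the strong Si–F bond, under weakly acidic buffered conditions that touch neither the lactone nor the two ring methoxy groups.

Step 9
Reactants: 17 6-(10-hydroxydecyl)-3,4-dimethoxy-5-methyl-2H-pyran-2-one; 18 thioacetic acid
Product: 19 lehualide H, S-[10-(3,4-dimethoxy-5-methyl-2-oxo-2H-pyran-6-yl)decyl] ethanethioate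
Conditions: PPh3, DIAD, 18, THF, 0 °C to rt
Reagents that add atoms: thioacetic acid 18, CC(=O)S
Why: Mitsunobu reaction: the phosphine–azodicarboxylate pair turns the primary hydroxyl group into a leaving group and the sulfur of thioacetic acid, which is acidic enough for this manifold, displaces it in an SN2 step under neutral conditions that spare the pyrone and never expose a free thiol.

## Compound list

1 | methyl 4-methoxyacetoacetate (methyl 4-methoxy-3-oxobutanoate) | COCC(=O)CC(=O)OC | starting material
2 | methyl 4-methoxy-2-methyl-3-oxobutanoate (racemic) | COCC(=O)C(C)C(=O)OC | intermediate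
3 | methyl 3,3,4-trimethoxy-2-methylbutanoate (racemic dimethyl ketal, not isolated) | COCC(OC)(OC)C(C)C(=O)OC | intermediate
4 | methyl (E)-3,4-dimethoxy-2-methylbut-2-enoate | COC/C(OC)=C(/C)C(=O)OC | intermediate
5 | N,O-dimethylhydroxylamine hydrochloride | CNOC.Cl | starting material
6 | (E)-N,3,4-trimethoxy-N,2-dimethylbut-2-enamide | COC/C(OC)=C(/C)C(=O)N(C)OC | intermediate
7 | 10-bromodecan-1-ol | OCCCCCCCCCCBr | starting material
8 | (10-bromodecyloxy)(tert-butyl)dimethylsilane | BrCCCCCCCCCCO[Si](C)(C)C(C)(C)C | intermediate
9 | [10-(tert-butyldimethylsilyloxy)decyl]magnesium bromide (not isolated) | Br[Mg]CCCCCCCCCCO[Si](C)(C)C(C)(C)C | intermediate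
10 | bromomagnesium (E)-14-(tert-butyldimethylsilyloxy)-1,2-dimethoxy-4-[methoxy(methyl)amino]-3-methyltetradec-2-en-4-olate (racemic, not isolated) | COC/C(OC)=C(/C)C(O[Mg]Br)(CCCCCCCCCCO[Si](C)(C)C(C)(C)C)N(C)OC | intermediate
11 | (E)-14-(tert-butyldimethylsilyloxy)-1,2-dimethoxy-3-methyltetradec-2-en-4-one | COC/C(OC)=C(/C)C(=O)CCCCCCCCCCO[Si](C)(C)C(C)(C)C | intermediate
12 | (1Z,3Z)-4,14-bis(tert-butyldimethylsilyloxy)-1,2-dimethoxy-3-methyltetradeca-1,3-diene | CO/C=C(\OC)/C(C)=C(\O[Si](C)(C)C(C)(C)C)CCCCCCCCCCO[Si](C)(C)C(C)(C)C | intermediate
13 | carbon monoxide | [C-]#[O+] | starting material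
14 | six-membered oxapalladacycle with ring atoms Pd, O1, C6, C5, C4, C3 (ancillary ligands omitted, not isolated) | COC1=C(OC)C(C)=C(CCCCCCCCCCO[Si](C)(C)C(C)(C)C)O[Pd]1 | intermediate
15 | seven-membered acyl oxapalladacycle with ring atoms Pd, C2, C3, C4, C5, C6, O1 (ancillary ligands omitted, not isolated) | COC1=C(OC)C(C)=C(CCCCCCCCCCO[Si](C)(C)C(C)(C)C)O[Pd]C1=O | intermediate
16 | 6-[10-(tert-butyldimethylsilyloxy)decyl]-3,4-dimethoxy-5-methyl-2H-pyran-2-one | COc1c(C)c(CCCCCCCCCCO[Si](C)(C)C(C)(C)C)oc(=O)c1OC | intermediate
17 | 6-(10-hydroxydecyl)-3,4-dimethoxy-5-methyl-2H-pyran-2-one | COc1c(C)c(CCCCCCCCCCO)oc(=O)c1OC | intermediate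
18 | thioacetic acid | CC(=O)S | starting material
19 | lehualide H | COc1c(C)c(CCCCCCCCCCSC(C)=O)oc(=O)c1OC | target

## Step count and risks

Total step count: 9. Longest linear sequence: 8 steps (steps 1, 2, 3, 5, 6, 7, 8, 9, from 1 to 19).

**1. Step 7 (labelled step).**
- **What may go wrong:** The palladium-bound dienolate may be lost before CO is taken up. This could happen by protonolysis back to the enone, by hydride elimination from the C5 methyl group, or by reduction of the catalyst by CO faster than turnover. Interception of the electron-rich diene by the quinone is a further drain.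
- **Fallback:** known chemistry (classical triketide lactonisation), setting out from Grignard reagent 9 (made from 8 as in step 5) and coming back at 16.
  - 9 is carboxylated with CO2 (THF, −20 °C; aq. NH4Cl, then citric acid) to 11-(tert-butyldimethylsilyloxy)undecanoic acid F1. 1,1'-Carbonyldiimidazole in THF converts it into 11-(tert-butyldimethylsilyloxy)-1-(imidazol-1-yl)undecan-1-one F2.
  - In parallel, methyl methoxyacetate is deprotonated with LiN(iPr)2 (THF, −78 °C) and acylated with propanoyl chloride (crossed Claisen condensation) to methyl 2-methoxy-3-oxopentanoate F3.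
  - Double deprotonation of F3 (NaH, then nBuLi, THF, 0 °C) and acylation of its more reactive C4 terminus with F2 gives methyl 15-(tert-butyldimethylsilyloxy)-2-methoxy-4-methyl-3,5-dioxopentadecanoate F4.
  - DBU in toluene at reflux lactonises it with loss of methanol to 6-[10-(tert-butyldimethylsilyloxy)decyl]-4-hydroxy-3-methoxy-5-methyl-2H-pyran-2-one F5. Me2SO4 with K2CO3 in acetone methylates the C4 hydroxyl group to give 16.

**2. Step 6.**
- **What may go wrong:** Enolisation may go toward the chain-side CH2, or may give regioisomers that cannot be separated. In step 7 these would be diverted into dehydrogenation.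
- **Fallback:** setting out from Weinreb amide 6 and coming back at 16, with the competing protons taken out of the substrate.
  - Dec-9-yn-1-ol is silylated (TBSCl, imidazole) to tert-butyl(dec-9-yn-1-yloxy)dimethylsilane F6. After deprotonation with nBuLi (THF, −78 °C) it adds to 6 to give (E)-14-(tert-butyldimethylsilyloxy)-1,2-dimethoxy-3-methyltetradec-2-en-5-yn-4-one F7.
  - This ketone has no hydrogen on the chain-side α-carbon, so TBSOTf and iPr2NEt can only give (1Z,3Z)-4,14-bis(tert-butyldimethylsilyloxy)-1,2-dimethoxy-3-methyltetradeca-1,3-dien-5-yne F8.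
  - The conditions of step 7 would then close 6-[10-(tert-butyldimethylsilyloxy)dec-1-yn-1-yl]-3,4-dimethoxy-5-methyl-2H-pyran-2-one F9, and H2 over Pd/C in EtOAc saturates the triple bond to give 16.

**3. Step 3.**
- **What may go wrong:** Acyl substitution at a push–pull, tetrasubstituted enoate may stall. The magnesium amide may also act as a base at the CH2OMe group or displace the β-methoxy group. The same deactivation could slow the acyl substitution of step 5.
- **Fallback:** setting out from ester 4 and coming back at 11, without any amide.
  - iBu2AlH (CH2Cl2, −78 °C) reduces 4 to (E)-3,4-dimethoxy-2-methylbut-2-en-1-ol F10, and MnO2 in CH2Cl2 oxidises it to (E)-3,4-dimethoxy-2-methylbut-2-enal F11.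
  - Grignard reagent 9 adds to the aldehyde (THF, −78 °C) to give racemic (E)-14-(tert-butyldimethylsilyloxy)-1,2-dimethoxy-3-methyltetradec-2-en-4-ol F12. Dess–Martin periodinane buffered with NaHCO3 oxidises the allylic alcohol to 11.

## Further compounds

F1 | step 7 | 11-(tert-butyldimethylsilyloxy)undecanoic acid | OC(=O)CCCCCCCCCCO[Si](C)(C)C(C)(C)C
F2 | step 7 | 11-(tert-butyldimethylsilyloxy)-1-(imidazol-1-yl)undecan-1-one | O=C(CCCCCCCCCCO[Si](C)(C)C(C)(C)C)n1ccnc1
F3 | step 7 | methyl 2-methoxy-3-oxopentanoate (racemic) | CCC(=O)C(OC)C(=O)OC
F4 | step 7 | methyl 15-(tert-butyldimethylsilyloxy)-2-methoxy-4-methyl-3,5-dioxopentadecanoate (stereoisomers and enol forms) | COC(=O)C(OC)C(=O)C(C)C(=O)CCCCCCCCCCO[Si](C)(C)C(C)(C)C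
F5 | step 7 | 6-[10-(tert-butyldimethylsilyloxy)decyl]-4-hydroxy-3-methoxy-5-methyl-2H-pyran-2-one | COc1c(O)c(C)c(CCCCCCCCCCO[Si](C)(C)C(C)(C)C)oc1=O
F6 | step 6 | tert-butyl(dec-9-yn-1-yloxy)dimethylsilane | C#CCCCCCCCCO[Si](C)(C)C(C)(C)C
F7 | step 6 | (E)-14-(tert-butyldimethylsilyloxy)-1,2-dimethoxy-3-methyltetradec-2-en-5-yn-4-one | COC/C(OC)=C(/C)C(=O)C#CCCCCCCCCO[Si](C)(C)C(C)(C)C
F8 | step 6 | (1Z,3Z)-4,14-bis(tert-butyldimethylsilyloxy)-1,2-dimethoxy-3-methyltetradeca-1,3-dien-5-yne | CO/C=C(\OC)/C(C)=C(\O[Si](C)(C)C(C)(C)C)C#CCCCCCCCCO[Si](C)(C)C(C)(C)C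
F9 | step 6 | 6-[10-(tert-butyldimethylsilyloxy)dec-1-yn-1-yl]-3,4-dimethoxy-5-methyl-2H-pyran-2-one | COc1c(C)c(C#CCCCCCCCCO[Si](C)(C)C(C)(C)C)oc(=O)c1OC
F10 | step 3 | (E)-3,4-dimethoxy-2-methylbut-2-en-1-ol | COC/C(OC)=C(/C)CO
F11 | step 3 | (E)-3,4-dimethoxy-2-methylbut-2-enal | COC/C(OC)=C(/C)C=O
F12 | step 3 | (E)-14-(tert-butyldimethylsilyloxy)-1,2-dimethoxy-3-methyltetradec-2-en-4-ol (racemic) | COC/C(OC)=C(/C)C(O)CCCCCCCCCCO[Si](C)(C)C(C)(C)C
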